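## Structural features

The target 19 is a spiro[5.5]undecane. Ring A (C1–C6) is a cyclohexane with a gem-dimethyl group at C1, a secondary bromide at C3 and a tertiary carbinol (CH3, OH) at C5. Ring B (C6–C11) is a cyclohexene (C7=C8) conjugated to an exocyclic bromomethylidene at C9 (C12), with the bromine on the C10 side (9E).

The rings share only C6, a fully substituted carbon wedged between the quaternary C1 and the tertiary carbinol C5. C5 and C6 are contiguous stereocentres and C3 stands 1,3 to C5. In the 3R,5S,6S isomer the C5 hydroxyl and the C11 arm lie on one face of ring A, and the C3 bromine, the C5 methyl and the C7 arm on the other.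

The fragile groups are the 1-bromo-1,3-diene (its geometry can drift under light, acid or radicals, and it is sensitive to strong reductants), the secondary bromide (E2) and the tertiary homoallylic alcohol (dehydration). On the way, any C3 oxygen leaving group is also at risk, because it sits β to C4 whenever negative charge is delocalised into ring A.

The real difficulty is C6: its two ring B arms differ only as an sp2 CH (C7) and a CH2 (C11), and it must be built with the right sense between two fully substituted neighbours. The geometry of C9=C12 is the second problem.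

The key step uses the fact that, in an α-ionone-type dienone, C6–H is doubly allylic (to C4=C5 and C7=C8) and vinylogously α to C9=O. A vinyl group (C10=C11) on the other side of C9 makes C6 and C11 the termini of a 3-oxido-hexatriene. The C3 oxygen together with the C1 gem-dimethyl group decides the face of ring A on which C11 arrives.

## Logic of the disconnections

19 to 18: the C3–Br bond is cut first because the secondary bromide is the group most easily lost to elimination and should be made last. It is traced to the C3 carbinol of opposite configuration in 18. All other functionality is then already present. The forward step must be a clean SN2 inversion at C3 that leaves the tertiary C5 hydroxyl alone.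

18 to 17 to 16: the C5–O bond and one C4–H bond are traced through the epoxide 17 to the C4=C5 alkene of 16. The cut is made here because the C3 hydroxyl of 16 lies on the face where the C5 oxygen is needed and can direct the oxidant. This removes the C5 stereocentre. The forward steps must epoxidise only the allylic-alcohol alkene in the presence of the bromodiene, and must deliver hydride to C4 and not to C5 or to the C–Br bond.

16 to 13 and 14: the C9=C12 double bond is cut to the ring ketone of 13 and the one-carbon phosphonium salt 14. This removes the bromodiene and leaves the enone that the key step produces. The forward step must place the bromine on the C10 side and must tolerate the free C3 hydroxyl, which is deliberately not re-protected.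

13 to 10 (key disconnection): the C6–C11 bond is cut, which opens ring B and removes the spiro stereocentre. What remains is the monocyclic dienone 10, whose C6 configuration is irrelevant. The forward step must deprotonate only at C6, close faster than the vinyl ketone is consumed intermolecularly, and take its facial bias from C3. The C3 hydroxyl of 10 is left free so that it enters as an alkoxide, which cannot be expelled from the C4 terminus of the anion.

10 to 8 and 9: the C9–C10 bond is cut to the N-methoxy-N-methylamide 8 and the vinyl Grignard reagent 9. The divinyl ketone is the most fragile intermediate, so it is made in the last operation before use, after the silyl group has gone. The forward step must stop at the ketone and keep the liberated amine from adding to it.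

8 to 7 to 5 and 6: the C7=C8 bond is cut to the aldehyde 5 and the stabilised ylide 6, after accounting for the silyl ether. A neutral olefination is required because 5 is enolisable at C6 and carries a C3 silyloxy group that a dienolate could expel. The forward step must give the E alkene.

5 to 4 to 3 to 2 to 1: oxidation-level changes lead from the aldehyde to the ester, and the C3 carbinol is traced to the ring ketone of the commercial racemic keto ester 1. One silyl group is used once, between 2 and 7. The forward reduction must be catalyst-controlled at C3 in both enantiomers of 1.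

## Other disconnections considered

Alternative 1: the cut is C6–C7, with the C6–O bond of an epoxide as the leaving group. In the forward step MeAlCl2 activates the C5–C6 epoxide of the epoxy vinylsilane A1. The silicon-bearing C7 attacks C6 anti to the departing oxygen, silicon is lost, and the spiro alcohol A2 results.
- In its favour: the C5 tertiary alcohol and the spiro centre are formed together with a fixed anti relation, so steps 10 and 11 of the chosen plan are not needed. That is a real advantage. Ring A can also come from the chiral pool, so C3 needs no asymmetric catalysis, which is equal to or better than step 1.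
- Against it: C6 lies next to quaternary C1, so the opening is likely to have carbocation character. Stereospecificity could then erode, and 1,2-shifts (a C1 methyl, ring contraction, or rearrangement to a ketone) are the natural competitors.
- The epoxide face in A1 must be set on a tetrasubstituted alkene with only a remote silyl ether to bias it, so the stereochemical problem is moved and not solved.
- A2 has a bare CH2 at C9. An allylic oxidation would have to precede a bromomethylenation that has the same geometric weakness as step 9.
- Comparison: on structure it is better at C5/C6 and worse at C9. On mechanism it is a cationic closure prone to rearrangement, against an anionic pericyclic closure whose main competitor is intermolecular. On step economy it is probably no shorter once the (Z)-vinylsilane tether and the C9 oxidation are counted.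

Alternative 2: the cut is C1–C6 in ring A. In the forward step Fe(acac)3 and PhSiH3 transfer a hydrogen atom to the isopropenyl group of the dienal A3. The tertiary C1 radical adds 6-exo to C6, the δ-carbon of the dienal, and reduction and protonation give the spiro enal A4.
- In its favour: both hydroxyls and C12 (as the aldehyde) are already present, so there is no epoxidation, hydride opening or one-carbon olefination after the key step. The conditions are neutral and tolerate free hydroxyls.
- The aldehyde also allows the bromodiene to be made through an E dienolate of defined geometry. On that point it is better than step 9.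
- Against it: the new bond joins two fully substituted carbons, so simple reduction of the radical or of the diene may compete.
- The sense at C6 would depend on the conformation of an acyclic chain whose C5 substituents (CH3, OH) are of similar size, which is less secure than a ring-locked bias.
- A3 contains a cyclohexa-1,3-diene carbaldehyde that is prone to aromatise, and its C5 tertiary carbinol must be made stereoselectively beforehand. The C7=C8 alkene must also be regenerated from C8=C9.
- Comparison: it is equal or better on the tail of the synthesis and on C12, and worse on the security of the key bond and on the precursor. The total step count is probably similar.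

Alternative 3: the cut is C9–C10 in ring B. In the forward step t-BuLi exchanges the iodide of A5, the primary alkyllithium adds syn (6-exo-dig) across the silyl alkyne, and BrCF2CF2Br brominates the α-silyl vinyllithium with retention to give A6.
- In its favour: the geometry of C9=C12 follows from the mechanism, which is clearly better than step 9, where nothing in the substrate directs the ylide. All carbons, C12 included, are in place.
- Against it: the key step creates no stereocentre. C6 must already be a defined quaternary centre carrying three different carbon arms in A5, and no short, selective way to that centre is evident. The hardest problem is therefore left to the precursor.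
- The α-silyl dienyllithium must hold its configuration until it is brominated.
- After A6 two desilylations, the epoxidation, the hydride opening and the C3 bromination remain, a longer tail than in the chosen plan.
- Comparison: it is better on the bromodiene, equal on the ring A endgame, and worse on the spiro centre, which is the point on which the chosen plan is built.

Key step: step 8

Assumption: 1 is used as the racemate and its ester-bearing centre (working C6) is carried as an epimer mixture until step 8 makes it planar. Spiro compounds are named with the working locants (ring A C1–C6, ring B C6–C11, exocyclic C12); 19 requires 3S in 10 and 3S,6S in 13.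

## Route

Step 1
Reactants: 1 ethyl 2,6,6-trimethyl-4-oxocyclohex-2-ene-1-carboxylate (racemate)
Product: 2 ethyl (4S)-4-hydroxy-2,6,6-trimethylcyclohex-2-ene-1-carboxylate (both C1 epimers)
Conditions: (R)-Me-CBS oxazaborolidine [(R)-1-methyl-3,3-diphenyltetrahydro-1H,3H-pyrrolo[1,2-c][1,3,2]oxazaborole] (0.2 equiv), BH3·SMe2 (0.7 equiv), THF, −20 °C; MeOH, then H2O
Reagents that add atoms: none
Why: Corey–Bakshi–Shibata reduction; the catalyst-bound borane attacks one face of the enone carbonyl under catalyst control, with the alkenyl arm in the role of the large group, so the (R)-catalyst should give the 4S carbinol in both C1 epimers (the enantiomeric catalyst would be used if the CH2–C(CH3)2 arm proved dominant). The ester and the trisubstituted alkene are inert to BH3 at this temperature.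

Step 2
Reactants: 2 ethyl (4S)-4-hydroxy-2,6,6-trimethylcyclohex-2-ene-1-carboxylate
Product: 3 ethyl (4S)-4-[(tert-butyldimethylsilyl)oxy]-2,6,6-trimethylcyclohex-2-ene-1-carboxylate
Conditions: TBSCl, imidazole, DMF, 20 °C
Reagents that add atoms: tert-butyldimethylsilyl chloride, `CC(C)(C)[Si](C)(C)Cl`
Why: Standard silylation of an unhindered secondary allylic alcohol; the ether protects the carbinol through the hydride reduction, the oxidation and the olefination.

Step 3
Reactants: 3 ethyl (4S)-4-[(tert-butyldimethylsilyl)oxy]-2,6,6-trimethylcyclohex-2-ene-1-carboxylate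
Product: 4 [(4S)-4-[(tert-butyldimethylsilyl)oxy]-2,6,6-trimethylcyclohex-2-en-1-yl]methanol
Conditions: i-Bu2AlH (2.5 equiv), CH2Cl2, −78 → 0 °C; aq. KNaC4H4O6
Reagents that add atoms: none
Why: Ester reduction by an aluminium hydride; full reduction to the alcohol is chosen because partial reduction of this hindered ester is hard to stop cleanly. The silyl ether and the alkene are inert.

Step 4
Reactants: 4 [(4S)-4-[(tert-butyldimethylsilyl)oxy]-2,6,6-trimethylcyclohex-2-en-1-yl]methanol
Product: 5 (4S)-4-[(tert-butyldimethylsilyl)oxy]-2,6,6-trimethylcyclohex-2-ene-1-carbaldehyde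
Conditions: Dess–Martin periodinane, NaHCO3, CH2Cl2, 0 → 20 °C
Reagents that add atoms: none
Why: Dess–Martin oxidation under buffered, essentially neutral conditions, so that the enolisable β,γ-unsaturated aldehyde neither moves its double bond into conjugation nor loses the C4 silyloxy group.

Step 5
Reactants: 5 (4S)-4-[(tert-butyldimethylsilyl)oxy]-2,6,6-trimethylcyclohex-2-ene-1-carbaldehyde; 6 N-methoxy-N-methyl-2-(triphenyl-λ5-phosphanylidene)acetamide
Product: 7 (2E)-3-[(4S)-4-[(tert-butyldimethylsilyl)oxy]-2,6,6-trimethylcyclohex-2-en-1-yl]-N-methoxy-N-methylprop-2-enamide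
Conditions: toluene, 90 °C
Reagents that add atoms: none
Why: Wittig reaction with a stabilised amide ylide; no external base is present, so the aldehyde is not enolised, and the stabilised ylide gives the E alkene (C7=C8).

Step 6
Reactants: 7 (2E)-3-[(4S)-4-[(tert-butyldimethylsilyl)oxy]-2,6,6-trimethylcyclohex-2-en-1-yl]-N-methoxy-N-methylprop-2-enamide
Product: 8 (2E)-3-[(4S)-4-hydroxy-2,6,6-trimethylcyclohex-2-en-1-yl]-N-methoxy-N-methylprop-2-enamide
Conditions: Bu4NF, AcOH, THF, 0 → 20 °C
Reagents that add atoms: none
Why: Fluoride desilylation, buffered with AcOH; it is done on the robust amide so that the later divinyl ketone never meets fluoride, and acid is avoided because the allylic carbinol dehydrates easily.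

Step 7
Reactants: 8 (2E)-3-[(4S)-4-hydroxy-2,6,6-trimethylcyclohex-2-en-1-yl]-N-methoxy-N-methylprop-2-enamide; 9 ethenylmagnesium bromide, CH2=CHMgBr
Product: 10 (1E)-1-[(4S)-4-hydroxy-2,6,6-trimethylcyclohex-2-en-1-yl]penta-1,4-dien-3-one (both ring C1 epimers)
Conditions: CH2=CHMgBr (3 equiv), THF, −78 → 0 °C; inverse quench into 1 M HCl, 0 °C
Reagents that add atoms: none
Why: Weinreb ketone synthesis; one equivalent of the Grignard reagent is spent on the hydroxyl, a further one adds to the amide carbonyl, and the N-methoxy-N-methylamide holds the addition at the ketone oxidation level until the quench. The cold acidic inverse quench protonates the released amine before it can add to the new vinyl ketone.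

Step 8
Reactants: 10 (1E)-1-[(4S)-4-hydroxy-2,6,6-trimethylcyclohex-2-en-1-yl]penta-1,4-dien-3-one
Product: 13 (3S,6S)-3-hydroxy-1,1,5-trimethylspiro[5.5]undeca-4,7-dien-9-one, via dipotassium oxido-trienolate 11 (not isolated), via dipotassium spiro dienolate 12 (not isolated)
Conditions: KN(SiMe3)2 (2.3 equiv), THF (0.01 M), −78 → 0 °C; AcOH, −78 °C
Reagents that add atoms: none
Why: The first equivalent of KN(SiMe3)2 turns the C3 hydroxyl into its alkoxide and the second removes the only acidic C–H, at C6 (doubly allylic and vinylogously α to C9=O; C10 is vinylic), so both C6 epimers of 10 give the same 3-oxido-hexatriene 11. Thermal disrotatory 6π-electrocyclisation of 11, accelerated by the oxyanion on C9, joins C6 to C11 and gives the cross-conjugated dienolate 12, which AcOH protonates at C10 to the conjugated enone 13. The closest known reaction type is the oxyanion-accelerated electrocyclisation of 3-oxido-hexatrienes (trienolates of divinyl ketones) to cyclohex-2-enones. Ring B is closed by this concerted six-electron pericyclic process and not by a stepwise polar attack. The one new stereocentre, C6, is controlled by C3: in the envelope of ring A (C2 as the flap) the C3 oxygen is pseudo-equatorial to avoid a 1,3-diaxial clash with a C1 methyl, the axial C1 methyl then shields the opposite face of C6, and C11 bonds on the face cis to the C3 oxygen (6S). The step needs site-selective deprotonation, closure faster than intermolecular conjugate addition to the vinyl ketone, the C8=C9 enolate bond with C7 and C10 on the same side, and retention of the C3 oxygen; these rest on the absence of other acidic hydrogens, on high dilution at low temperature, on rotation within the delocalised potassium trienolate, and on the fact that an alkoxide, unlike a silyl ether, cannot leave from the C4 terminus of the anion.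

Step 9
Reactants: 13 (3S,6S)-3-hydroxy-1,1,5-trimethylspiro[5.5]undeca-4,7-dien-9-one; 14 (bromomethyl)triphenylphosphonium bromide
Product: 16 (3S,6S,9E)-9-(bromomethylidene)-1,1,5-trimethylspiro[5.5]undeca-4,7-dien-3-ol, via (bromomethylidene)triphenylphosphorane 15 (not isolated)
Conditions: 14 (3.5 equiv), KOt-Bu (3.3 equiv), THF, −78 °C; then 13, −78 → 20 °C; chromatography
Reagents that add atoms: none
Why: Wittig bromomethylenation; the ylide 15 adds 1,2 to the enone carbonyl, and an excess makes protection of the C3 hydroxyl unnecessary. Under salt-free kinetic conditions the bromine is expected, though only modestly, to prefer the side of the sp3 carbon C10, the bulkier flank, which is the 9E geometry; the 9Z isomer would be removed by chromatography.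

Step 10
Reactants: 16 (3S,6S,9E)-9-(bromomethylidene)-1,1,5-trimethylspiro[5.5]undeca-4,7-dien-3-ol
Product: 17 (3S,4S,5R,6S,9E)-9-(bromomethylidene)-4,5-epoxy-1,1,5-trimethylspiro[5.5]undec-7-en-3-ol
Conditions: VO(acac)2 (0.05 equiv), t-BuOOH (1.5 equiv), CH2Cl2, 0 → 20 °C
Reagents that add atoms: tert-butyl hydroperoxide, `CC(C)(C)OO`
Why: Hydroxyl-directed epoxidation; the vanadium catalyst bound to the C3 hydroxyl delivers the peroxide oxygen to C4=C5 on the face of that hydroxyl, which sets C4 and C5 with the oxygen cis to C3–O and to C11. The bromodiene has no allylic hydroxyl and should not be epoxidised at a competitive rate.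

Step 11
Reactants: 17 (3S,4S,5R,6S,9E)-9-(bromomethylidene)-4,5-epoxy-1,1,5-trimethylspiro[5.5]undec-7-en-3-ol
Product: 18 (3S,5S,6S,9E)-9-(bromomethylidene)-1,1,5-trimethylspiro[5.5]undec-7-ene-3,5-diol
Conditions: NaAlH2(OCH2CH2OCH3)2 (3 equiv), THF, 0 → 20 °C; aq. KNaC4H4O6
Reagents that add atoms: none
Why: Hydride opening of a trisubstituted epoxide; SN2 attack at the secondary C4, anti to the epoxide oxygen, is the only accessible path because C5 is tertiary and flanked by the spiro carbon, so the C5–O bond is kept and the tertiary alcohol appears cis to the C3 hydroxyl (syn-1,3-diol). The alkenyl bromide should not be reduced by this hydride at or below room temperature.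

Step 12
Reactants: 18 (3S,5S,6S,9E)-9-(bromomethylidene)-1,1,5-trimethylspiro[5.5]undec-7-ene-3,5-diol
Product: 19 (3R,5S,6S,9E)-3-bromo-9-(bromomethylidene)-1,1,5-trimethylspiro[5.5]undec-7-en-5-ol
Conditions: PPh3, CBr4, CH2Cl2, 0 → 20 °C
Reagents that add atoms: carbon tetrabromide, `BrC(Br)(Br)Br`
Why: Appel bromination; PPh3/CBr4 activates the secondary C3 hydroxyl and bromide displaces it in an SN2 reaction with inversion (3S carbinol to 3R bromide, bromine equatorial). The tertiary C5 hydroxyl next to the spiro carbon is too hindered to be activated, and its cis-1,3 relation to C3 rules out backside participation.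

## Compound list

1 | ethyl 2,6,6-trimethyl-4-oxocyclohex-2-ene-1-carboxylate (racemate) | `CCOC(=O)C1C(C)=CC(=O)CC1(C)C` | starting material
2 | ethyl (4S)-4-hydroxy-2,6,6-trimethylcyclohex-2-ene-1-carboxylate (C1 epimers) | `CC1(C)C[C@H](O)C=C(C)C1C(=O)OCC` | intermediate
3 | ethyl (4S)-4-[(tert-butyldimethylsilyl)oxy]-2,6,6-trimethylcyclohex-2-ene-1-carboxylate | `CC1(C)C[C@H](O[Si](C)(C)C(C)(C)C)C=C(C)C1C(=O)OCC` | intermediate
4 | [(4S)-4-[(tert-butyldimethylsilyl)oxy]-2,6,6-trimethylcyclohex-2-en-1-yl]methanol | `CC1(C)C[C@H](O[Si](C)(C)C(C)(C)C)C=C(C)C1CO` | intermediate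
5 | (4S)-4-[(tert-butyldimethylsilyl)oxy]-2,6,6-trimethylcyclohex-2-ene-1-carbaldehyde | `CC1(C)C[C@H](O[Si](C)(C)C(C)(C)C)C=C(C)C1C=O` | intermediate
6 | N-methoxy-N-methyl-2-(triphenyl-λ5-phosphanylidene)acetamide | `CON(C)C(=O)C=P(c1ccccc1)(c1ccccc1)c1ccccc1` | starting material
7 | (2E)-3-[(4S)-4-[(tert-butyldimethylsilyl)oxy]-2,6,6-trimethylcyclohex-2-en-1-yl]-N-methoxy-N-methylprop-2-enamide | `CC1(C)C[C@H](O[Si](C)(C)C(C)(C)C)C=C(C)C1/C=C/C(=O)N(C)OC` | intermediate
8 | (2E)-3-[(4S)-4-hydroxy-2,6,6-trimethylcyclohex-2-en-1-yl]-N-methoxy-N-methylprop-2-enamide | `CC1(C)C[C@H](O)C=C(C)C1/C=C/C(=O)N(C)OC` | intermediate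
9 | ethenylmagnesium bromide, CH2=CHMgBr | `C=C[Mg]Br` | starting material
10 | (1E)-1-[(4S)-4-hydroxy-2,6,6-trimethylcyclohex-2-en-1-yl]penta-1,4-dien-3-one (ring C1 epimers) | `CC1(C)C[C@H](O)C=C(C)C1/C=C/C(=O)C=C` | intermediate
11 | dipotassium (2E)-1-[(4S)-2,6,6-trimethyl-4-oxidocyclohex-2-en-1-ylidene]penta-2,4-dien-3-olate | `[K+].[K+].CC1(C)C[C@H]([O-])C=C(C)C1=C/C=C(/[O-])C=C` | intermediate
12 | dipotassium (3S,6S)-1,1,5-trimethylspiro[5.5]undeca-4,7,9-triene-3,9-bis(olate) | `[K+].[K+].CC1(C)C[C@H]([O-])C=C(C)[C@@]12C=CC([O-])=CC2` | intermediate
13 | (3S,6S)-3-hydroxy-1,1,5-trimethylspiro[5.5]undeca-4,7-dien-9-one | `CC1(C)C[C@H](O)C=C(C)[C@@]12C=CC(=O)CC2` | intermediate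
14 | (bromomethyl)triphenylphosphonium bromide | `BrC[P+](c1ccccc1)(c1ccccc1)c1ccccc1.[Br-]` | starting material
15 | (bromomethylidene)triphenylphosphorane | `BrC=P(c1ccccc1)(c1ccccc1)c1ccccc1` | intermediate
16 | (3S,6S,9E)-9-(bromomethylidene)-1,1,5-trimethylspiro[5.5]undeca-4,7-dien-3-ol | `CC1(C)C[C@H](O)C=C(C)[C@@]12C=C/C(=C/Br)CC2` | intermediate
17 | (3S,4S,5R,6S,9E)-9-(bromomethylidene)-4,5-epoxy-1,1,5-trimethylspiro[5.5]undec-7-en-3-ol | `CC1(C)C[C@H](O)[C@@H]2O[C@]2(C)[C@@]13C=C/C(=C/Br)CC3` | intermediate
18 | (3S,5S,6S,9E)-9-(bromomethylidene)-1,1,5-trimethylspiro[5.5]undec-7-ene-3,5-diol | `CC1(C)C[C@H](O)C[C@](C)(O)[C@@]12C=C/C(=C/Br)CC2` | intermediate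
19 | (3R,5S,6S,9E)-3-bromo-9-(bromomethylidene)-1,1,5-trimethylspiro[5.5]undec-7-en-5-ol | `CC1(C)C[C@@H](Br)C[C@](C)(O)[C@@]12C=C/C(=C/Br)CC2` | target

## Step count and least certain steps

Total step count: 12. Longest linear sequence: 12 steps (1 to 19); 6, 9 and 14 are purchased.

Step 8 (key step). The most likely failure is intermolecular conjugate addition or anionic oligomerisation of the vinyl ketone outrunning ring closure. The C6 terminus is fully substituted and must turn a ring carbon inward in the transition state, and part of the trienolate may form with the unproductive C8=C9 geometry. A weaker facial bias than expected is the second concern. The fallback sets out from 5 and forms the same C6–C11 bond in a stepwise polar way. Michael addition of 5 to but-3-en-2-one under pyrrolidine catalysis, with C11 entering anti to the axial C1 methyl, gives the keto aldehyde F1. Intramolecular aldol condensation (KOH, MeOH) closes ring B to the silyl ether F2, and Bu4NF/AcOH returns the route at 13.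

Step 9. Poor geometric control at C9=C12 is the main risk: the two flanks of the carbonyl (sp2 CH and CH2) differ little and nothing in the substrate directs the ylide. Enolisation at C10 and decay of the labile ylide may also lower conversion. The fallback sets out from 13 and fixes the geometry through an enal.
- Silylation (TBSCl, imidazole) gives the silyl ether F2.
- Wittig methoxymethylenation (Ph3P=CHOCH3) gives the methyl dienol ether F3, and aqueous oxalic acid hydrolyses it to the conjugated enal F4.
- KN(SiMe3)2 removes a C7 hydrogen from the s-trans enal and PhNTf2 traps the dienolate on oxygen as the E dienyl triflate F5, with the oxygen on the C10 side.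
- Pd(PPh3)4, Me3SnSnMe3 and LiCl give the dienylstannane F6, and N-bromosuccinimide gives the bromodiene silyl ether F7, both with retention.
- Bu4NF returns the route at 16.

Step 12. E2 elimination from the activated C3 oxygen may compete, since anti-periplanar hydrogens at C2 and C4 are available when the leaving group is axial. The activated phosphorus may also be trapped by the cis C5 hydroxyl, which would stall the displacement. The fallback sets out from 18 and separates activation from displacement. ClCH2SO2Cl and pyridine give the chloromethanesulfonate F8, and LiBr in DMF displaces it with inversion, returning the route at 19.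

Step 1. Enantiocontrol may erode, because the two flanks of the ketone (CH=C(CH3) and CH2–C(CH3)2) are of similar size and the racemic ester centre creates matched and mismatched pairs. The fallback sets out from 1. NaBH4/CeCl3·7H2O gives the stereoisomer mixture of allylic alcohols F9. Lipase-catalysed acylation with vinyl acetate is then expected, by the usual empirical model for secondary alcohols, to acetylate the 4R alcohols to the acetate F10 and leave the 4S alcohols, which rejoin the route at 2.

Step 11. Hydride may be too slow to open the epoxide at C4, which is deactivated by the neighbouring aluminium-bound C3 oxygen, and forcing the reaction risks loss of the vinylic bromine. The fallback sets out from 13 and reorders the tail so that the bromodiene never meets a hydride. VO(acac)2/t-BuOOH gives the epoxy enone F11. LiAlH4 opens the epoxide at C4 and reduces the ketone, giving the triol F12. MnO2 reoxidises only the allylic C9 carbinol to the dihydroxy enone F13. Bromomethylenation with 14 and KOt-Bu in excess then rejoins the route at 18.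

## Further compounds

F1 | step 8 | (1S,4S)-4-[(tert-butyldimethylsilyl)oxy]-2,6,6-trimethyl-1-(3-oxobutyl)cyclohex-2-ene-1-carbaldehyde | `CC1(C)C[C@H](O[Si](C)(C)C(C)(C)C)C=C(C)[C@]1(C=O)CCC(C)=O`
F2 | step 8 | (3S,6S)-3-[(tert-butyldimethylsilyl)oxy]-1,1,5-trimethylspiro[5.5]undeca-4,7-dien-9-one | `CC1(C)C[C@H](O[Si](C)(C)C(C)(C)C)C=C(C)[C@@]12C=CC(=O)CC2`
F3 | step 9 | tert-butyl{[(3S,6S)-9-(methoxymethylidene)-1,1,5-trimethylspiro[5.5]undeca-4,7-dien-3-yl]oxy}dimethylsilane (both C9=C12 isomers) | `CC1(C)C[C@H](O[Si](C)(C)C(C)(C)C)C=C(C)[C@@]12C=CC(=COC)CC2`
F4 | step 9 | (3S,6S)-3-[(tert-butyldimethylsilyl)oxy]-1,1,5-trimethylspiro[5.5]undeca-4,8-diene-9-carbaldehyde | `CC1(C)C[C@H](O[Si](C)(C)C(C)(C)C)C=C(C)[C@@]12CC=C(C=O)CC2`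
F5 | step 9 | (E)-[(3S,6S)-3-[(tert-butyldimethylsilyl)oxy]-1,1,5-trimethylspiro[5.5]undeca-4,7-dien-9-ylidene]methyl trifluoromethanesulfonate | `CC1(C)C[C@H](O[Si](C)(C)C(C)(C)C)C=C(C)[C@@]12C=C/C(=C/OS(=O)(=O)C(F)(F)F)CC2`
F6 | step 9 | tert-butyldimethyl{[(3S,6S,9E)-1,1,5-trimethyl-9-[(trimethylstannyl)methylidene]spiro[5.5]undeca-4,7-dien-3-yl]oxy}silane | `CC1(C)C[C@H](O[Si](C)(C)C(C)(C)C)C=C(C)[C@@]12C=C/C(=C/[Sn](C)(C)C)CC2`
F7 | step 9 | {[(3S,6S,9E)-9-(bromomethylidene)-1,1,5-trimethylspiro[5.5]undeca-4,7-dien-3-yl]oxy}(tert-butyl)dimethylsilane | `CC1(C)C[C@H](O[Si](C)(C)C(C)(C)C)C=C(C)[C@@]12C=C/C(=C/Br)CC2`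
F8 | step 12 | (3S,5S,6S,9E)-9-(bromomethylidene)-5-hydroxy-1,1,5-trimethylspiro[5.5]undec-7-en-3-yl chloromethanesulfonate | `CC1(C)C[C@H](OS(=O)(=O)CCl)C[C@](C)(O)[C@@]12C=C/C(=C/Br)CC2`
F9 | step 1 | ethyl 4-hydroxy-2,6,6-trimethylcyclohex-2-ene-1-carboxylate (all stereoisomers) | `CCOC(=O)C1C(C)=CC(O)CC1(C)C`
F10 | step 1 | ethyl (4R)-4-acetoxy-2,6,6-trimethylcyclohex-2-ene-1-carboxylate (C1 epimers) | `CC1(C)C[C@@H](OC(C)=O)C=C(C)C1C(=O)OCC`
F11 | step 11 | (3S,4S,5R,6S)-4,5-epoxy-3-hydroxy-1,1,5-trimethylspiro[5.5]undec-7-en-9-one | `CC1(C)C[C@H](O)[C@@H]2O[C@]2(C)[C@@]13C=CC(=O)CC3`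
F12 | step 11 | (3S,5S,6S)-1,1,5-trimethylspiro[5.5]undec-7-ene-3,5,9-triol (C9 epimers) | `CC1(C)C[C@H](O)C[C@](C)(O)[C@@]12C=CC(O)CC2`
F13 | step 11 | (3S,5S,6S)-3,5-dihydroxy-1,1,5-trimethylspiro[5.5]undec-7-en-9-one | `CC1(C)C[C@H](O)C[C@](C)(O)[C@@]12C=CC(=O)CC2`
A1 | alternative 1 | ring A 5,6-epoxide (oxygen cis to the C3 silyloxy group) with C3–OSi(t-Bu)(CH3)2 and a (4Z)-5-(trimethylsilyl)pent-4-en-1-yl chain on C6 | `CC1(C)C[C@H](O[Si](C)(C)C(C)(C)C)C[C@]2(C)O[C@]12CCC/C=C\[Si](C)(C)C`
A2 | alternative 1 | (3S,5S,6S)-3-[(tert-butyldimethylsilyl)oxy]-1,1,5-trimethylspiro[5.5]undec-7-en-5-ol | `CC1(C)C[C@H](O[Si](C)(C)C(C)(C)C)C[C@](C)(O)[C@@]12C=CCCC2`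
A3 | alternative 2 | 4-[(2S,4S)-2,4-dihydroxy-6-methylhept-6-en-2-yl]cyclohexa-1,3-diene-1-carbaldehyde | `CC(=C)C[C@H](O)C[C@](C)(O)C1=CC=C(C=O)CC1`
A4 | alternative 2 | (3S,5S,6S)-3,5-dihydroxy-1,1,5-trimethylspiro[5.5]undec-8-ene-9-carbaldehyde | `CC1(C)C[C@H](O)C[C@](C)(O)[C@@]12CC=C(C=O)CC2`
A5 | alternative 3 | (4S)-4-silyloxy-2,6,6-trimethylcyclohex-2-ene whose ring C1 (working C6) carries a 2-iodoethyl arm cis to the silyloxy group and a (1Z)-4-(trimethylsilyl)but-1-en-3-yn-1-yl arm | `CC1(C)C[C@H](O[Si](C)(C)C(C)(C)C)C=C(C)[C@@]1(CCI)/C=C\C#C[Si](C)(C)C`
A6 | alternative 3 | {[(3S,6S,9E)-9-[bromo(trimethylsilyl)methylidene]-1,1,5-trimethylspiro[5.5]undeca-4,7-dien-3-yl]oxy}(tert-butyl)dimethylsilane (bromine cis to C10) | `CC1(C)C[C@H](O[Si](C)(C)C(C)(C)C)C=C(C)[C@@]12C=C/C(=C(/Br)[Si](C)(C)C)CC2`
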